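**Retrosynthetic overview**
- Praesorether G comes from its octa-O-methyl ether by one global aryl methyl ether cleavage that leaves both methyl esters in place.
- The two diaryl ether C–O bonds come from a twofold SNAr of the ring B and ring D phenoxides of a triaryl core on a fluoro-ester-aldehyde (rings A and E).
- Key step: both Ar–CH2–Ar bonds are made in one pot. A ring B aldehyde, as its N-unsubstituted hydrazone, acts as a benzylic carbanion (carbonyl polarity reversed) and is coupled twice with the ring C dibromide under nickel catalysis.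
- The ring B aldehyde comes from 2,4-dimethoxy-6-methylbenzaldehyde (Dakin, silylation, lithiation–formylation), the dibromide from 3,5-dimethoxytoluene, and the fluoro-ester-aldehyde from 3-fluoro-5-methylanisole (bromination, one-pot double metalation).
- No ring is constructed: all five benzene rings are bought. Rings B and D are joined to ring C first, then rings A and E are attached.

Assumption: the target SMILES has no stereocentre and no stereogenic double bond, so the compound is achiral and no enantiocontrol is needed; the only stereodescriptor in the route is the E geometry of a transient hydrazone.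

**Step 1**
Reactants: 1 2,4-dimethoxy-6-methylbenzaldehyde
Product: 3 2,4-dimethoxy-6-methylphenol, via aryl formate 2 (not isolated)
Conditions: mCPBA, CH2Cl2, 0 °C → rt; then K2CO3 (cat.), MeOH, rt
Reagents that add atoms: mCPBA, O=C(OO)c1cccc(Cl)c1
Why: Dakin-type Baeyer–Villiger oxidation, in which the electron-rich aryl group migrates to give formate 2 and catalytic methanolysis then frees the phenol.

**Step 2**
Reactants: 3 2,4-dimethoxy-6-methylphenol
Product: 4 (2,4-dimethoxy-6-methylphenoxy)triisopropylsilane
Conditions: TIPSCl, imidazole, DMF, 50 °C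
Reagents that add atoms: triisopropylsilyl chloride, CC(C)[Si](Cl)(C(C)C)C(C)C
Why: Imidazole-assisted O-silylation gives a bulky, non-coordinating silyl ether that tolerates organolithium and nickel chemistry and is later removed by fluoride in the same pot as the ether formation.

**Step 3**
Reactants: 4 (2,4-dimethoxy-6-methylphenoxy)triisopropylsilane
Product: 7 2,6-dimethoxy-4-methyl-3-(triisopropylsilyloxy)benzaldehyde, via aryllithium 5 (not isolated), via lithium amino-alkoxide 6 (not isolated)
Conditions: n-BuLi, TMEDA, THF, 0 °C; DMF, 0 °C → rt; 1 M HCl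
Reagents that add atoms: N,N-dimethylformamide, CN(C)C=O
Why: Directed ortho-metalation removes the only ring hydrogen flanked by two methoxy groups, and DMF trapping (Bouveault formylation) places the future bridge carbon there.

**Step 4**
Reactants: 8 1,3-dimethoxy-5-methylbenzene
Product: 10 2,4-dibromo-1,5-dimethoxy-3-methylbenzene, via monobromide 9 (not isolated)
Conditions: NBS (2.1 equiv), MeCN, 0 °C → rt
Reagents that add atoms: N-bromosuccinimide, O=C1CCC(=O)N1Br
Why: Twofold electrophilic aromatic bromination, each bromine entering para to one methoxy and ortho to the other, so that both land on the carbons flanking the methyl group.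

**Step 5**
Reactants: 7 2,6-dimethoxy-4-methyl-3-(triisopropylsilyloxy)benzaldehyde (2.6 equiv); 10 2,4-dibromo-1,5-dimethoxy-3-methylbenzene
Product: 13 1,5-dimethoxy-3-methyl-2,4-bis{[2,6-dimethoxy-4-methyl-3-(triisopropylsilyloxy)phenyl]methyl}benzene, via hydrazone 11 (not isolated), via mono-coupled bromide 12 (not isolated)
Conditions: 7, N2H4·H2O, THF, rt; then 10, Ni(cod)2 (20 mol%), PMe3 (40 mol%), K3PO4, THF, 80 °C (sealed)
Reagents that add atoms: none
Why: Proposed new method: the N-unsubstituted hydrazone 11 is a benzylic carbanion equivalent (aldehyde carbon made nucleophilic), so after oxidative addition of each C–Br bond to zerovalent nickel the deprotonated hydrazone binds the aryl–nickel bromide (divalent nickel), loses N2 in a Wolff–Kishner-type step and the benzyl–aryl bond forms by reductive elimination, joining an aldehyde carbon and an aryl bromide carbon (both natural electrophiles) twice in one pot without creating a stereocentre; the closest known reaction type is the nickel-catalysed deoxygenative cross-coupling of aldehyde hydrazones with single, less hindered aryl halides, extended here to a double coupling of di-ortho-substituted partners.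

**Step 6**
Reactants: 14 1-fluoro-3-methoxy-5-methylbenzene
Product: 15 2-bromo-1-fluoro-5-methoxy-3-methylbenzene
Conditions: NBS, MeCN, rt
Reagents that add atoms: N-bromosuccinimide, O=C1CCC(=O)N1Br
Why: Electrophilic aromatic bromination of an anisole is para-selective with NBS in MeCN, which marks the carbon between F and CH3 that will carry the ester.

**Step 7**
Reactants: 15 2-bromo-1-fluoro-5-methoxy-3-methylbenzene
Product: 20 methyl 2-fluoro-3-formyl-4-methoxy-6-methylbenzoate, via aryllithium 16 (not isolated), via amino-alkoxide 17 (not isolated), via dilithio species 18 (not isolated), via ester amino-alkoxide 19 (not isolated)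
Conditions: LiN(iPr)2, THF, −78 °C; DMF (1.0 equiv), −78 °C; n-BuLi (2.1 equiv, one equivalent re-lithiates the liberated amine), −78 °C; ClCO2Me (3.5 equiv), −78 → 0 °C; 1 M HCl
Reagents that add atoms: N,N-dimethylformamide, CN(C)C=O; methyl chloroformate, COC(=O)Cl
Why: The amide base lithiates only the C–H between F and OMe (directed ortho-metalation, no bromine–lithium exchange), the DMF adduct 17 stays as an in situ protected aldehyde (α-amino alkoxide), and bromine–lithium exchange then fixes the second carbanion between F and CH3 for methoxycarbonylation before acid releases the aldehyde.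

**Step 8**
Reactants: 13 1,5-dimethoxy-3-methyl-2,4-bis{[2,6-dimethoxy-4-methyl-3-(triisopropylsilyloxy)phenyl]methyl}benzene; 20 methyl 2-fluoro-3-formyl-4-methoxy-6-methylbenzoate (2.5 equiv)
Product: 23 dimethyl 2,2'-{(4,6-dimethoxy-2-methyl-1,3-phenylene)bis[methylene(2,4-dimethoxy-6-methyl-3,1-phenylene)oxy]}bis(3-formyl-4-methoxy-6-methylbenzoate), via dicaesium bis-phenoxide 21 (not isolated), via mono-ether caesium phenoxide 22 (not isolated)
Conditions: CsF (2.5 equiv), DMF, rt; then 20, 80 °C
Reagents that add atoms: none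
Why: Fluoride-triggered desilylative SNAr, in which CsF unmasks the two phenoxides and each displaces the fluoride of 20 (activated by ortho-formyl and ortho-ester groups) through a Meisenheimer complex, the released fluoride regenerating CsF.

**Step 9**
Reactants: 23 dimethyl 2,2'-{(4,6-dimethoxy-2-methyl-1,3-phenylene)bis[methylene(2,4-dimethoxy-6-methyl-3,1-phenylene)oxy]}bis(3-formyl-4-methoxy-6-methylbenzoate)
Product: 24 Praesorether G
Conditions: BBr3 (20 equiv), CH2Cl2, −78 → 0 °C; ice-water
Reagents that add atoms: none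
Why: Lewis acid ether cleavage, in which BBr3 binds the eight aryl methyl ether oxygens and bromide removes the methyl groups (SN2), while the two di-ortho-substituted, non-chelated methyl benzoates react much more slowly at or below 0 °C.

**Compound list**
1 | 2,4-dimethoxy-6-methylbenzaldehyde | COc1cc(C)c(C=O)c(OC)c1 | starting material
2 | 2,4-dimethoxy-6-methylphenyl formate | COc1cc(C)c(OC=O)c(OC)c1 | intermediate
3 | 2,4-dimethoxy-6-methylphenol | COc1cc(C)c(O)c(OC)c1 | intermediate
4 | (2,4-dimethoxy-6-methylphenoxy)triisopropylsilane | COc1cc(C)c(O[Si](C(C)C)(C(C)C)C(C)C)c(OC)c1 | intermediate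
5 | [2,6-dimethoxy-4-methyl-3-(triisopropylsilyloxy)phenyl]lithium | COc1cc(C)c(O[Si](C(C)C)(C(C)C)C(C)C)c(OC)c1[Li] | intermediate
6 | lithium (dimethylamino)[2,6-dimethoxy-4-methyl-3-(triisopropylsilyloxy)phenyl]methanolate (racemic, transient) | COc1cc(C)c(O[Si](C(C)C)(C(C)C)C(C)C)c(OC)c1C(O[Li])N(C)C | intermediate
7 | 2,6-dimethoxy-4-methyl-3-(triisopropylsilyloxy)benzaldehyde | COc1cc(C)c(O[Si](C(C)C)(C(C)C)C(C)C)c(OC)c1C=O | intermediate
8 | 1,3-dimethoxy-5-methylbenzene (3,5-dimethoxytoluene) | COc1cc(C)cc(OC)c1 | starting material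
9 | 2-bromo-1,5-dimethoxy-3-methylbenzene | COc1cc(C)c(Br)c(OC)c1 | intermediate
10 | 2,4-dibromo-1,5-dimethoxy-3-methylbenzene | COc1cc(OC)c(Br)c(C)c1Br | intermediate
11 | (E)-{[2,6-dimethoxy-4-methyl-3-(triisopropylsilyloxy)phenyl]methylidene}hydrazine | COc1cc(C)c(O[Si](C(C)C)(C(C)C)C(C)C)c(OC)c1/C=N/N | intermediate
12 | [3-[(3-bromo-4,6-dimethoxy-2-methylphenyl)methyl]-2,4-dimethoxy-6-methylphenoxy]triisopropylsilane | COc1cc(OC)c(Br)c(C)c1Cc1c(OC)cc(C)c(O[Si](C(C)C)(C(C)C)C(C)C)c1OC | intermediate
13 | 1,5-dimethoxy-3-methyl-2,4-bis{[2,6-dimethoxy-4-methyl-3-(triisopropylsilyloxy)phenyl]methyl}benzene | COc1cc(OC)c(Cc2c(OC)cc(C)c(O[Si](C(C)C)(C(C)C)C(C)C)c2OC)c(C)c1Cc1c(OC)cc(C)c(O[Si](C(C)C)(C(C)C)C(C)C)c1OC | intermediate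
14 | 1-fluoro-3-methoxy-5-methylbenzene (3-fluoro-5-methylanisole) | COc1cc(C)cc(F)c1 | starting material
15 | 2-bromo-1-fluoro-5-methoxy-3-methylbenzene | COc1cc(C)c(Br)c(F)c1 | intermediate
16 | (3-bromo-2-fluoro-6-methoxy-4-methylphenyl)lithium | COc1cc(C)c(Br)c(F)c1[Li] | intermediate
17 | lithium (3-bromo-2-fluoro-6-methoxy-4-methylphenyl)(dimethylamino)methanolate (racemic, transient) | COc1cc(C)c(Br)c(F)c1C(O[Li])N(C)C | intermediate
18 | lithium (dimethylamino)(2-fluoro-3-lithio-6-methoxy-4-methylphenyl)methanolate | COc1cc(C)c([Li])c(F)c1C(O[Li])N(C)C | intermediate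
19 | lithium (dimethylamino)[2-fluoro-6-methoxy-3-(methoxycarbonyl)-4-methylphenyl]methanolate | COc1cc(C)c(C(=O)OC)c(F)c1C(O[Li])N(C)C | intermediate
20 | methyl 2-fluoro-3-formyl-4-methoxy-6-methylbenzoate | COC(=O)c1c(C)cc(OC)c(C=O)c1F | intermediate
21 | dicaesium 3,3'-[(4,6-dimethoxy-2-methyl-1,3-phenylene)bis(methylene)]bis(2,4-dimethoxy-6-methylphenolate) | [Cs+].[Cs+].COc1cc(OC)c(Cc2c(OC)cc(C)c([O-])c2OC)c(C)c1Cc1c(OC)cc(C)c([O-])c1OC | intermediate
22 | caesium phenolate of the mono-ether (one ring B oxygen arylated by 20, the other still phenoxide) | [Cs+].COC(=O)c1c(C)cc(OC)c(C=O)c1Oc1c(C)cc(OC)c(Cc2c(OC)cc(OC)c(Cc3c(OC)cc(C)c([O-])c3OC)c2C)c1OC | intermediate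
23 | dimethyl 2,2'-{(4,6-dimethoxy-2-methyl-1,3-phenylene)bis[methylene(2,4-dimethoxy-6-methyl-3,1-phenylene)oxy]}bis(3-formyl-4-methoxy-6-methylbenzoate) (octa-O-methyl Praesorether G) | COC(=O)c1c(C)cc(OC)c(C=O)c1Oc1c(C)cc(OC)c(Cc2c(OC)cc(OC)c(Cc3c(OC)cc(C)c(Oc4c(C=O)c(OC)cc(C)c4C(=O)OC)c3OC)c2C)c1OC | intermediate
24 | Praesorether G | COC(=O)c1c(C)cc(O)c(C=O)c1Oc1c(C)cc(O)c(Cc2c(O)cc(O)c(Cc3c(O)cc(C)c(Oc4c(C=O)c(O)cc(C)c4C(=O)OC)c3O)c2C)c1O | target

**Step count**
Total steps: 9. Longest linear sequence: 6 (steps 1, 2, 3, 5, 8, 9).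

**Three steps most likely to fail**

Step 5 (double hydrazone coupling). Both partners are di-ortho-substituted, so the second coupling may stall at 12, and the hydrazone can instead be reduced to the methylarene or form the azine. The fallback sets out from 7 and comes back at 13. It keeps the benzylic carbon as the nucleophile but makes it an organozinc reagent. Aldehyde 7 is reduced with NaBH4 in MeOH to [2,6-dimethoxy-4-methyl-3-(triisopropylsilyloxy)phenyl]methanol F1. SOCl2 in CH2Cl2 at 0 °C converts it into [3-(chloromethyl)-2,4-dimethoxy-6-methylphenoxy]triisopropylsilane F2. Zn dust and LiCl in THF insert to give {[2,6-dimethoxy-4-methyl-3-(triisopropylsilyloxy)phenyl]methyl}zinc chloride F3. Twofold Negishi coupling of F3 with dibromide 10 (Pd(OAc)2, SPhos, THF, 60 °C) then gives 13.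

Step 7 (one-pot double metalation). Incomplete first deprotonation, loss of LiF from 18 to an aryne, or over-reaction with excess DMF would lower the yield. The fallback sets out from 15 and comes back at 20, and installs the ester by catalytic carbonylation instead of a second carbanion. Compound 15 is lithiated with LiN(iPr)2 and quenched with DMF as before, but worked up at once to isolate 3-bromo-2-fluoro-6-methoxy-4-methylbenzaldehyde F4. Palladium-catalysed methoxycarbonylation of F4 (Pd(OAc)2, Xantphos, CO 1 atm, MeOH, NaOAc, toluene, 80 °C) gives 20.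

Step 9 (global demethylation). Eight ether cleavages must outrun attack on two methyl esters, and the Lewis acid could promote condensation of the aldehydes with the freed resorcinol rings. The fallback sets out from 23 and comes back at 24, and gives up ester survival on purpose. Excess BBr3 in CH2Cl2 at rt cleaves all ten O-methyl groups to give 2,2'-{(4,6-dihydroxy-2-methyl-1,3-phenylene)bis[methylene(2,4-dihydroxy-6-methyl-3,1-phenylene)oxy]}bis(3-formyl-4-hydroxy-6-methylbenzoic acid) F5. The two carboxylic acids are then re-esterified selectively with TMSCHN2 (2 equiv, toluene/MeOH, 0 °C), the much less acidic and hydrogen-bonded phenols staying free, to give 24.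

**Further compounds**
F1 | step 5 | [2,6-dimethoxy-4-methyl-3-(triisopropylsilyloxy)phenyl]methanol | COc1cc(C)c(O[Si](C(C)C)(C(C)C)C(C)C)c(OC)c1CO
F2 | step 5 | [3-(chloromethyl)-2,4-dimethoxy-6-methylphenoxy]triisopropylsilane | COc1cc(C)c(O[Si](C(C)C)(C(C)C)C(C)C)c(OC)c1CCl
F3 | step 5 | {[2,6-dimethoxy-4-methyl-3-(triisopropylsilyloxy)phenyl]methyl}zinc chloride | COc1cc(C)c(O[Si](C(C)C)(C(C)C)C(C)C)c(OC)c1C[Zn]Cl
F4 | step 7 | 3-bromo-2-fluoro-6-methoxy-4-methylbenzaldehyde | COc1cc(C)c(Br)c(F)c1C=O
F5 | step 9 | 2,2'-{(4,6-dihydroxy-2-methyl-1,3-phenylene)bis[methylene(2,4-dihydroxy-6-methyl-3,1-phenylene)oxy]}bis(3-formyl-4-hydroxy-6-methylbenzoic acid) | OC(=O)c1c(C)cc(O)c(C=O)c1Oc1c(C)cc(O)c(Cc2c(O)cc(O)c(Cc3c(O)cc(C)c(Oc4c(C=O)c(O)cc(C)c4C(=O)O)c3O)c2C)c1O
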